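## Structural features

The target, methyl 7α-acetoxylabd-8(17)-en-15-oate (labdane numbering throughout), is a trans-fused decalin: ring A (C1–C5, C10) carries a gem-dimethyl group at C4, ring B (C5–C10) carries an exocyclic methylene at C8 and an axial (α) acetoxy group at C7, and the rings share C5 (α-H) and the quaternary C10 (β-methyl). C9 bears, equatorially and cis to the C10 methyl, the C11–C15 chain, which ends in a methyl ester and holds an isolated methyl-bearing stereocentre at C13. C5, C10 and C9 are contiguous and C7 faces C9 across the sp2 carbon C8, so four of the five stereocentres depend on one another, while C13 is too remote to be controlled from the ring and is best brought in as an enantiopure fragment. The fragile elements are the allylic secondary acetate (ionisation, SN2′ transposition, elimination), the exocyclic alkene (acid moves it into the ring) and two different esters, so the C7 oxygen and the C8 methylene belong at the very end. The real difficulty is the C4–C5 bond, which joins a quaternary carbon to a ring-fusion methine next to the quaternary C10, together with the anti relationship of H5 and the C10 methyl and the absolute configuration at C10. The key step exploits that C5 is the γ-carbon of a ring B enone (C8 carbonyl, C6=C7): as the linear silyl dienol ether C8(OSi)=C7–C6=C5 it is nucleophilic at C5, and a C4 cation held on the C1–C3 tether from C10 can reach C5 only through a six-membered ring. The same enone keeps C5 (vinylogous α) and C9 (α) epimerisable after ring closure and leaves the carbonyl at C8, exactly where the methylene must be built. Precursor 17 and enone 19 were compared centre by centre with 23 and map onto it unchanged (C9, C10, C13; also C5 in 19), so no structure needs correcting; what needs correcting is the expectation of a trans-selective closure under kinetic control, which the analysis in step 10 does not support.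

## Logic of the disconnections

23 ⇒ 22. The C7 O–acyl bond is cut first. The allylic acetate is the most labile group, so it goes on last. The forward step only has to acylate a hindered axial hydroxyl without ionising it.

22 ⇒ 21. The C7–O bond is cut, back to the bare exocyclic alkene. This removes a stereocentre and lets the C8=C17 alkene, needed anyway, direct an allylic oxidation. The forward step must choose the C7 methylene over the C9 methine and deliver oxygen on the α face.

21 ⇒ 20. The C8=C17 bond is cut to the C8 ketone. The carbonyl is the handle that the key step leaves behind, and it keeps C9 epimerisable to its stable configuration. The methylenation must spare the methyl ester.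

20 ⇒ 19. Two hydrogens (C6, C7) are removed to return to the enone. This costs one trivial step and restores the conjugation that makes C5 a γ-carbon. The forward reduction creates no stereocentre.

19 ⇒ 17 (through 18). The C4–C5 bond is cut and ring A opens. The bicycle becomes a monocycle, quaternary C4 becomes a tertiary chloride and the C5 stereocentre disappears. The forward step needs a regiodefined linear dienol ether, γ- rather than α-attack, and the trans fusion. The closure is expected to give 18 first, so 19 is planned to arise by equilibration, not by kinetic control.

17 ⇒ 16. The O–Si bond is cut and a hydrogen returned to C5. The demand is removal of the γ-proton (C5), not the α′-proton (C9).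

16 ⇒ 14. The C6=C7 unsaturation is removed. The forward dehydrogenation has only one easy direction, since C10 is quaternary and C9 is a hindered methine, but it must tolerate the ester and the chloride.

14 ⇒ 13. The C4–Cl bond is cut to the trisubstituted alkene. The alkene is the form in which the tether survives the organometallic and reductive steps. The forward step is a Markovnikov addition of HCl.

13 ⇒ 11 ⇒ 9. The C9–H and C11–H bonds, then the C11–O bond, are reinstated, leading back to an aldol. A hindered C9 enolate does not alkylate reliably with an unactivated primary halide, whereas it does add to an aldehyde. The price is a dehydration and a chemoselective conjugate reduction that leaves C9 uncontrolled, which is acceptable because C9 is set later.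

9 ⇒ 4 + 5 + 6. The C9–C11 and C1–C10 bonds are cut in one operation. Three fragments result, two of them commercial. The forward step demands catalyst control of the enantiofacial addition at C10 and use of the conjugate-addition enolate, which is regiodefined at C9; an enolate made later from the ketone would form on the C7 side.

4 ⇒ 3 ⇒ 2 ⇒ 1. The oxidation level at C11 is adjusted and the ester C–O bond is cut to the meso anhydride. C13 arises by desymmetrisation. The demands are catalyst differentiation of enantiotopic carbonyls and reduction of the acid in preference to the ester.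

## Other disconnections considered

Alternative 1: The cut removes C4–C5 and C1–C10 from a ring B enone A1 that already carries the C7 oxygen, and leaves C2=C3 for a later metathesis.
- Forward key step: triflimide would catalyse conjugate addition of prenyltrimethylsilane A2 through its γ-carbon to A1, placing the 1,1-dimethylallyl group (C4) on C5 anti to the C7 silyloxy group. MeLi would open the resulting silyl enol ether to the lithium enolate, and allyl bromide A3 would alkylate C10 anti to the new C5 substituent to give A4. Ring-closing metathesis (second-generation Grubbs catalyst) would then give the Δ2-octalone A5.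
- In its favour: the C7 oxygen is present and configured from the start. Quaternary C4 is attached by a polarity-matched addition to an enone β-carbon. The trans relationship of H5 and the C10 methyl follows from two substrate-controlled steps.
- Against it here: A4 and A5 have their carbonyl at C9, where 23 has a CH bearing the side chain. C8 is a bare methylene between that carbonyl and the β-silyloxy carbon C7. Adding C17 at C8, attaching the C11–C15 chain (with C13) to the neopentyl C9 carbonyl, removing the C9 oxygen and setting 9α-H would all be done on a β-silyloxy ketone that can lose the C7 oxygen by E1cB elimination whenever C8 is enolised.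
- Comparison: on ring-fusion control this alternative is better than the chosen plan, which must equilibrate C5. On reliability of C4–C5 bond formation it is at least equal. On step economy up to the decalin it is shorter. The chosen plan delivers the carbonyl at C8 and the full chain at C9, so only four functional-group steps remain after ring closure, and there it is the shorter.

Alternative 2: The cut removes C5–C10 and C7–C8, so that both rings come from the acyclic keto enoate A6.
- Forward key step: condensation with a chiral primary amine would give the more substituted secondary enamine, whose α-carbon C10 adds to the enoate β-carbon C5 (ring A; C10 and C5 set together). Methoxide would then drive Claisen acylation of the methyl-ketone carbon C8 by the C7 ester (ring B) to give the 7,9-dione A7.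
- In its favour: two rings, two C–C bonds and both fusion centres form in one operation from a simple chain. The C5/C10 relationship is fixed in a compact cyclic transition state and cannot epimerise later. The C7 oxygen is already in place.
- Against it here: the acceptor carbon C5 is neopentylic, so the Michael step is slow. A7 has oxygen on C9 and no carbon on C8. C9 would have to change from a carbonyl into a CH bearing the chain (addition to the more hindered of two carbonyls, then deoxygenation), C17 would have to be added at C8, and the alkene would have to end up exocyclic and not in the more stable tetrasubstituted Δ8 position.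
- Comparison: in skeletal bonds per step and in ring-fusion control this alternative is better. The chosen key step closes only one ring and sets C10 in a separate catalytic step, but 19 already contains every carbon of 23 except C17 and the acetyl group. The alternative is superior in building the decalin and inferior in what remains afterwards.

Alternative 3: The cut excises C7 (bonds C6–C7 and C7–C8) and leads back to the B-nor hydrindanone A8 with the complete side chain.
- Forward key step: Sc(OTf)3 would activate the C8 carbonyl toward addition of trimethylsilyldiazomethane A9. Loss of dinitrogen with 1,2-shift of the C6 methylene inserts C7, and protodesilylation of the α-silyl ketone gives A10, which is the same compound as 20.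
- In its favour: C5, C9, C10 and C13 are all settled before ring B reaches its final size, so no ring-fusion question arises at the key step. From A10 onward the endgame would be identical to steps 12–14.
- Against it: the insertion must choose the C6 methylene over the C9 methine (the other migration gives the 7-oxo isomer), stop after one homologation and not epimerise C9 at the activated carbonyl. The difficulty is moved, not removed: A8 is a trans-fused hydrindanone with an angular methyl, more strained than the decalin and with the same C4/C5/C10 congestion, and no shorter enantioselective assembly of it is apparent.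
- Comparison: on ring-fusion control it is better than the chosen plan, and in the endgame it is equal. On mechanism the ring expansion is the more predictable single step. On structure and step economy it spends a step that creates no stereocentre of 23 and only reaches the point that step 11 of the chosen plan reaches by a hydrogenation.

Key step: step 10

Remark on the chemistry: compounds 13–17 are carried as mixtures of C9 epimers (named and drawn as the epimer that maps onto 23) because C9 is set by equilibration in step 10, and the enantiomeric series of the alcoholysis catalyst (step 1) and of the carbene ligand (step 4) are assumed to be chosen so that (S)-2 and the (R)-configured quaternary centre of 8 result.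

Step 1
Reactants: 1 3-methylglutaric anhydride
Product: 2 (S)-5-methoxy-3-methyl-5-oxopentanoic acid
Conditions: MeOH (10 equiv), (DHQD)2AQN or (DHQ)2AQN (10 mol%; the pseudoenantiomer that gives the (S)-acid), Et2O, −40 °C
Reagents that add atoms: methanol, CO
Why: Desymmetrising alcoholysis of a meso anhydride by a bifunctional cinchona alkaloid catalyst; general-base activation of methanol differentiates the enantiotopic carbonyls and so sets C13, and the catalyst is recovered by acid extraction.

Step 2
Reactants: 2 (S)-5-methoxy-3-methyl-5-oxopentanoic acid
Product: 3 methyl (S)-5-hydroxy-3-methylpentanoate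
Conditions: BH3·SMe2 (1.1 equiv), THF, −10 °C to rt; then MeOH
Reagents that add atoms: none
Why: Borane reduces a carboxylic acid (through its acyloxyborane) much faster than an ester, so only the acid terminus becomes the C11 alcohol and C13 is untouched; the hydroxy ester is kept cold and used at once because it lactonises easily.

Step 3
Reactants: 3 methyl (S)-5-hydroxy-3-methylpentanoate
Product: 4 methyl (S)-3-methyl-5-oxopentanoate
Conditions: TEMPO (10 mol%), PhI(OAc)2 (1.1 equiv), CH2Cl2, rt
Reagents that add atoms: none
Why: Oxoammonium-mediated oxidation of a primary alcohol stops at the aldehyde under neutral anhydrous conditions, which also suppresses lactonisation; C13 is β to both carbonyls and cannot epimerise.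

Step 4
Reactants: 5 5-bromo-2-methylpent-2-ene; 6 3-methylcyclohex-2-en-1-one; 4 methyl (S)-3-methyl-5-oxopentanoate
Product: 9 methyl (3S)-5-hydroxy-3-methyl-5-[(2R)-2-methyl-2-(4-methylpent-3-en-1-yl)-6-oxocyclohexyl]pentanoate (aldol; mixture at the ring methine C9 and the carbinol C11), via Grignard reagent 7 (not isolated), via magnesium enolate 8 (not isolated)
Conditions: 5, Mg turnings, Et2O, reflux; then 6 (1.05 equiv), Cu(OTf)2 (3 mol%), chiral C2-symmetric imidazolinium chloride (carbene precursor, 4 mol%), Et2O, −30 to 0 °C; then 4 (0.9 equiv), −78 °C; sat. aq. NH4Cl at −78 °C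
Reagents that add atoms: none
Why: Copper-catalysed asymmetric conjugate addition of a Grignard reagent to a β-substituted cyclohexenone under chiral carbene control sets the quaternary C10; the magnesium enolate formed is regiodefined at C9, so its aldol addition to 4 makes C9–C11 on the hindered side that an enolate generated from the isolated ketone would avoid. The configurations at C9 and C11 are of no consequence (C11 is removed in step 5 and C9 is set in step 10), and the Grignard reagent is kept limiting so that none is left to attack 4.

Step 5
Reactants: 9 methyl (3S)-5-hydroxy-3-methyl-5-[(2R)-2-methyl-2-(4-methylpent-3-en-1-yl)-6-oxocyclohexyl]pentanoate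
Product: 11 methyl (3S)-3-methyl-5-[(2R)-2-methyl-2-(4-methylpent-3-en-1-yl)-6-oxocyclohexylidene]pentanoate (E/Z mixture), via mesylate 10 (not isolated)
Conditions: MsCl (1.5 equiv), Et3N (3 equiv), CH2Cl2, 0 °C; then DBU (2 equiv), rt
Reagents that add atoms: none
Why: Sulfonylation followed by E1cB elimination of a β-sulfonyloxy ketone; mesylation of the secondary alcohol is faster than its lactonisation onto the ester, and the alkene geometry is irrelevant because the double bond is reduced next.

Step 6
Reactants: 11 methyl (3S)-3-methyl-5-[(2R)-2-methyl-2-(4-methylpent-3-en-1-yl)-6-oxocyclohexylidene]pentanoate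
Product: 13 methyl (3S)-3-methyl-5-[(1R,2R)-2-methyl-2-(4-methylpent-3-en-1-yl)-6-oxocyclohexyl]pentanoate together with its (1S,2R) epimer, via silyl enol ether 12 (not isolated)
Conditions: [(Ph3P)CuH]6 (5 mol%), PhMe2SiH (1.5 equiv), toluene, rt; then 1 M HCl, THF, 0 °C
Reagents that add atoms: none
Why: Copper hydride conjugate reduction delivers hydride to the exocyclic β-carbon C11 and leaves the isolated trisubstituted alkene and the ester alone; hydrolysis of the silyl enol ether protonates C9 without control, which is accepted because C9 stays α to the C8 carbonyl until it is equilibrated in step 10.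

Step 7
Reactants: 13 methyl (3S)-3-methyl-5-[(1R,2R)-2-methyl-2-(4-methylpent-3-en-1-yl)-6-oxocyclohexyl]pentanoate (with C9 epimer)
Product: 14 methyl (3S)-5-[(1R,2R)-2-(4-chloro-4-methylpentyl)-2-methyl-6-oxocyclohexyl]-3-methylpentanoate (with C9 epimer)
Conditions: HCl (g, dry), CH2Cl2, −78 to 0 °C
Reagents that add atoms: hydrogen chloride, Cl
Why: Markovnikov hydrochlorination of a trisubstituted alkene through the tertiary cation; at low temperature the ketone and ester are inert, and the chloride is the latent C4 cation for the key step.

Step 8
Reactants: 14 methyl (3S)-5-[(1R,2R)-2-(4-chloro-4-methylpentyl)-2-methyl-6-oxocyclohexyl]-3-methylpentanoate (with C9 epimer)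
Product: 16 methyl (3S)-5-[(1R,6S)-6-(4-chloro-4-methylpentyl)-6-methyl-2-oxocyclohex-3-en-1-yl]-3-methylpentanoate (with C9 epimer), via trimethylsilyl enol ether 15 (not isolated)
Conditions: LiN(SiMe3)2 (1.1 equiv), TMSCl (1.5 equiv), THF, −78 °C; pentane/aq. NaHCO3 work-up; then Pd(OAc)2 (1.1 equiv), MeCN, rt
Reagents that add atoms: none
Why: Saegusa oxidation; kinetic enolisation takes the C7 methylene (C9 is a hindered methine and the ester is less acidic), and the divalent palladium enolate can β-eliminate only toward C6, giving the Δ6 enone. The tertiary chloride survives base at −78 °C and palladium acetate at rt.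

Step 9
Reactants: 16 methyl (3S)-5-[(1R,6S)-6-(4-chloro-4-methylpentyl)-6-methyl-2-oxocyclohex-3-en-1-yl]-3-methylpentanoate (with C9 epimer)
Product: 17 methyl (3S)-5-[(1R,6S)-2-(tert-butyldimethylsilyloxy)-6-(4-chloro-4-methylpentyl)-6-methylcyclohexa-2,4-dien-1-yl]-3-methylpentanoate (with C9 epimer)
Conditions: TBSOTf (1.3 equiv), Et3N (2.5 equiv), CH2Cl2, −78 to 0 °C, then rt until the isomer composition is constant; Et3N-deactivated silica
Reagents that add atoms: tert-butyldimethylsilyl trifluoromethanesulfonate, CC(C)(C)[Si](C)(C)OS(=O)(=O)C(F)(F)F
Why: Soft enolisation of an enone; O-silylation followed by loss of a γ-proton from C5 gives the linear, through-conjugated dienol ether. Removal of the α′-proton at C9 would need a tetrasubstituted enol ether crowded by the quaternary C10 and the C11 chain, and the amine/ammonium triflate medium lets the isomers equilibrate toward the linear one; the ester is not enolised under these conditions.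

Step 10
Reactants: 17 methyl (3S)-5-[(1R,6S)-2-(tert-butyldimethylsilyloxy)-6-(4-chloro-4-methylpentyl)-6-methylcyclohexa-2,4-dien-1-yl]-3-methylpentanoate (with C9 epimer)
Product: 19 methyl (5S,9R,10S,13S)-8-oxo-17-norlabd-6-en-15-oate (trans-fused; 5α-H; 9α-H), via cis-fused 5-epimer 18 (not isolated)
Conditions: TiCl4 (2.2 equiv), 2,6-di-tert-butyl-4-methylpyridine (0.3 equiv), CH2Cl2 (0.02 M), −78 to −40 °C; sat. aq. NaHCO3; crude then NaOMe (0.3 equiv), MeOH, 40 °C
Reagents that add atoms: none
Why: TiCl4 (the second equivalent is taken up by the ester carbonyl) abstracts chloride from C4; the tertiary cation is captured by C5, the γ-terminus of the 1-silyloxy-1,3-diene, and the silyloxocarbenium ion formed loses its silyl group to chloride, so the C4–C5 bond and the Δ6-8-enone arise in one operation. The closest known reaction type is the Lewis-acid-mediated tert-alkylation of silyl enol ethers by tertiary chlorides and its γ-selective vinylogous form with silyl dienol ethers, here run intramolecularly. Ring A closes in a six-membered enolexo-exo mode: the C1–C3 tether lets C4 reach C5 through a chair, whereas bonding at C7 would require a bridged eight-membered ring, and this secures γ- over α-attack; the hindered pyridine removes HCl so that the dienol ether is not protodesilylated. The new stereocentre C5 is the critical one: the bond must form perpendicular to the diene plane, and the unstrained chair (tether pseudoequatorial on C10, methyl pseudoaxial, cation approaching anti to the methyl) leads to the cis-fused epimer 18, while trans fusion would require approach syn to the axial methyl; kinetic trans-selectivity is therefore not assumed. Control is thermodynamic: C5 is vinylogously α and C9 is α to the C8 carbonyl, so methoxide in methanol (degenerate for the methyl ester) equilibrates both centres through the extended and cross-conjugated dienolates toward 19, which has H5 anti to the C10 methyl, no ring bond axial on ring A and the C9 chain equatorial. The margin in favour of 19 is expected to be real but not large, so any residual 18 is separated and resubmitted; C10 and C13 cannot epimerise.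

Step 11
Reactants: 19 methyl (5S,9R,10S,13S)-8-oxo-17-norlabd-6-en-15-oate
Product: 20 methyl (5S,9R,10S,13S)-8-oxo-17-norlabdan-15-oate
Conditions: H2 (1 atm), 10% Pd/C, EtOAc, rt
Reagents that add atoms: none
Why: Heterogeneous hydrogenation of the disubstituted conjugated alkene; no stereocentre is created, the ketone and ester are untouched, and C5 is thereby fixed against further epimerisation.

Step 12
Reactants: 20 methyl (5S,9R,10S,13S)-8-oxo-17-norlabdan-15-oate
Product: 21 methyl (5S,9S,10S,13S)-labd-8(17)-en-15-oate
Conditions: Ph3PCH3Br (3 equiv), NaN(SiMe3)2 (2.8 equiv), THF, 0 °C; then 20, 0 to 45 °C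
Reagents that add atoms: methyltriphenylphosphonium bromide, C[P+](c1ccccc1)(c1ccccc1)c1ccccc1.[Br-]
Why: Wittig methylenation; the unstabilised ylide attacks the ketone far faster than the methyl ester, and reversible enolisation toward C9 is harmless because C9 already has its thermodynamic configuration.

Step 13
Reactants: 21 methyl (5S,9S,10S,13S)-labd-8(17)-en-15-oate
Product: 22 methyl (5S,7R,9R,10S,13S)-7-hydroxylabd-8(17)-en-15-oate (7α-OH)
Conditions: SeO2 (0.5 equiv), t-BuOOH (2.5 equiv, in decane), CH2Cl2, 0 °C to rt
Reagents that add atoms: selenium dioxide, O=[Se]=O; tert-butyl hydroperoxide, CC(C)(C)OO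
Why: Allylic hydroxylation by an ene reaction at the exocyclic methylene followed by [2,3]-sigmatropic shift of the allylseleninic acid, which returns the double bond to C8=C17. The C7 methylene reacts in preference to the C9 methine, and oxygen is delivered axially on the α face, anti to the C10 methyl, to give the 7α alcohol.

Step 14
Reactants: 22 methyl (5S,7R,9R,10S,13S)-7-hydroxylabd-8(17)-en-15-oate
Product: 23 methyl (5S,7R,9R,10S,13S)-7-acetoxylabd-8(17)-en-15-oate (the target)
Conditions: Ac2O (3 equiv), pyridine, DMAP (10 mol%), CH2Cl2, 0 °C to rt
Reagents that add atoms: acetic anhydride, CC(=O)OC(C)=O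
Why: Nucleophile-catalysed acylation of the axial allylic alcohol on oxygen, with retention at C7; the basic, non-ionising conditions avoid allylic transposition and migration of the exocyclic alkene.

## Compound list

1 | 3-methylglutaric anhydride | CC1CC(=O)OC(=O)C1 | starting material
2 | (S)-5-methoxy-3-methyl-5-oxopentanoic acid | OC(=O)C[C@H](C)CC(=O)OC | intermediate
3 | methyl (S)-5-hydroxy-3-methylpentanoate | OCC[C@H](C)CC(=O)OC | intermediate
4 | methyl (S)-3-methyl-5-oxopentanoate | O=CC[C@H](C)CC(=O)OC | intermediate
5 | 5-bromo-2-methylpent-2-ene | CC(C)=CCCBr | starting material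
6 | 3-methylcyclohex-2-en-1-one | CC1=CC(=O)CCC1 | starting material
7 | (4-methylpent-3-en-1-yl)magnesium bromide | CC(C)=CCC[Mg]Br | intermediate (not isolated)
8 | bromomagnesium (R)-3-methyl-3-(4-methylpent-3-en-1-yl)cyclohex-1-en-1-olate | Br[Mg]OC1=C[C@@](C)(CCC=C(C)C)CCC1 | intermediate (not isolated)
9 | methyl (3S)-5-hydroxy-3-methyl-5-[(2R)-2-methyl-2-(4-methylpent-3-en-1-yl)-6-oxocyclohexyl]pentanoate (mixture at C9 and C11) | O=C1CCC[C@](C)(CCC=C(C)C)C1C(O)C[C@H](C)CC(=O)OC | intermediate
10 | methyl (3S)-3-methyl-5-[(2R)-2-methyl-2-(4-methylpent-3-en-1-yl)-6-oxocyclohexyl]-5-(methylsulfonyloxy)pentanoate | O=C1CCC[C@](C)(CCC=C(C)C)C1C(OS(C)(=O)=O)C[C@H](C)CC(=O)OC | intermediate (not isolated)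
11 | methyl (3S)-3-methyl-5-[(2R)-2-methyl-2-(4-methylpent-3-en-1-yl)-6-oxocyclohexylidene]pentanoate (E/Z mixture) | O=C1CCC[C@](C)(CCC=C(C)C)C1=CC[C@H](C)CC(=O)OC | intermediate
12 | methyl (3S)-5-[(6R)-2-(dimethylphenylsilyloxy)-6-methyl-6-(4-methylpent-3-en-1-yl)cyclohex-1-en-1-yl]-3-methylpentanoate | C[Si](C)(c1ccccc1)OC1=C(CC[C@H](C)CC(=O)OC)[C@@](C)(CCC=C(C)C)CCC1 | intermediate (not isolated)
13 | methyl (3S)-3-methyl-5-[(1R,2R)-2-methyl-2-(4-methylpent-3-en-1-yl)-6-oxocyclohexyl]pentanoate (with its (1S,2R) epimer) | O=C1CCC[C@](C)(CCC=C(C)C)[C@H]1CC[C@H](C)CC(=O)OC | intermediate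
14 | methyl (3S)-5-[(1R,2R)-2-(4-chloro-4-methylpentyl)-2-methyl-6-oxocyclohexyl]-3-methylpentanoate (with its C9 epimer) | O=C1CCC[C@](C)(CCCC(C)(C)Cl)[C@H]1CC[C@H](C)CC(=O)OC | intermediate
15 | methyl (3S)-5-[(1R,6S)-6-(4-chloro-4-methylpentyl)-6-methyl-2-(trimethylsilyloxy)cyclohex-2-en-1-yl]-3-methylpentanoate (with its C9 epimer) | C[Si](C)(C)OC1=CCC[C@](C)(CCCC(C)(C)Cl)[C@H]1CC[C@H](C)CC(=O)OC | intermediate (not isolated)
16 | methyl (3S)-5-[(1R,6S)-6-(4-chloro-4-methylpentyl)-6-methyl-2-oxocyclohex-3-en-1-yl]-3-methylpentanoate (with its C9 epimer) | O=C1C=CC[C@](C)(CCCC(C)(C)Cl)[C@H]1CC[C@H](C)CC(=O)OC | intermediate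
17 | methyl (3S)-5-[(1R,6S)-2-(tert-butyldimethylsilyloxy)-6-(4-chloro-4-methylpentyl)-6-methylcyclohexa-2,4-dien-1-yl]-3-methylpentanoate (with its C9 epimer) | CC(C)(C)[Si](C)(C)OC1=CC=C[C@](C)(CCCC(C)(C)Cl)[C@H]1CC[C@H](C)CC(=O)OC | intermediate
18 | methyl (5R,10S,13S)-8-oxo-17-norlabd-6-en-15-oate (cis-fused, 5β-H; C9 epimers, drawn 9R) | O=C1C=C[C@@H]2C(C)(C)CCC[C@]2(C)[C@H]1CC[C@H](C)CC(=O)OC | intermediate (not isolated)
19 | methyl (5S,9R,10S,13S)-8-oxo-17-norlabd-6-en-15-oate | O=C1C=C[C@H]2C(C)(C)CCC[C@]2(C)[C@H]1CC[C@H](C)CC(=O)OC | intermediate
20 | methyl (5S,9R,10S,13S)-8-oxo-17-norlabdan-15-oate | O=C1CC[C@H]2C(C)(C)CCC[C@]2(C)[C@H]1CC[C@H](C)CC(=O)OC | intermediate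
21 | methyl (5S,9S,10S,13S)-labd-8(17)-en-15-oate | C=C1CC[C@H]2C(C)(C)CCC[C@]2(C)[C@H]1CC[C@H](C)CC(=O)OC | intermediate
22 | methyl (5S,7R,9R,10S,13S)-7-hydroxylabd-8(17)-en-15-oate | C=C1[C@H](O)C[C@H]2C(C)(C)CCC[C@]2(C)[C@H]1CC[C@H](C)CC(=O)OC | intermediate
23 | methyl (5S,7R,9R,10S,13S)-7-acetoxylabd-8(17)-en-15-oate = methyl (3S)-5-[(1R,3R,4aS,8aS)-3-acetoxy-5,5,8a-trimethyl-2-methylidenedecahydronaphthalen-1-yl]-3-methylpentanoate | C=C1[C@H](OC(C)=O)C[C@H]2C(C)(C)CCC[C@]2(C)[C@H]1CC[C@H](C)CC(=O)OC | target

## Step count and least certain steps

Total step count: 14. Longest linear sequence: 14 steps (1 to 23); 11 steps from 5 and 6.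

Step 10 (key step). Two processes may fail. The tertiary cation may lose a proton, or the dienol ether may be protodesilylated, faster than the C4–C5 bond forms. More probably, ring closure occurs with cis fusion under kinetic control and the base equilibration stops at a mixture, because the preference for the trans-fused enone is modest. Fallback, setting out from the crude mixture of 18 and 19 and returning at 20:
- Ketalisation with ethylene glycol and TsOH (benzene, water removal) passes through the dienol ether and moves the alkene out of conjugation. It gives the Δ5 ketal methyl (13S)-8,8-(ethylenedioxy)-17-norlabd-5-en-15-oate F1, in which C5 is no longer a stereocentre.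
- Hydrogen-atom-transfer hydrogenation (Mn(dpm)3, that is tris(dipivaloylmethanato)manganese, with PhSiH3 and t-BuOOH in i-PrOH) generates the tertiary C5 radical. It should take its hydrogen on the α face, anti to the axial methyls on C10 and C4, to give the trans-fused ketal methyl (13S)-8,8-(ethylenedioxy)-17-norlabdan-15-oate F2.
- PPTS in wet acetone, then NaOMe/MeOH (which restores any exchanged ester and sets C9), rejoins the route at 20.

Step 9. Deprotonation may occur at C9 instead of C5. The cross-conjugated dienol ether that results is nucleophilic at C9, from which a six-membered closure onto C4 is also conceivable, so regiochemical purity matters. Fallback, setting out from 16 and returning at 17: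
- Radical bromination (NBS, AIBN, PhCF3, 80 °C) at the only allylic position gives the 5-bromo derivative of 16 (bromine on labdane C5, epimer mixture) F3.
- Reductive silylation (activated Zn, TMEDA, TBSCl, THF–MeCN, 0 °C) generates the extended zinc dienolate without any deprotonation step and silylates it on oxygen to give 17.

Step 4. The hindered magnesium enolate may act as a base toward the enolisable aldehyde, add too slowly, or the aldolate may attack the methyl ester. Fallback, setting out from 8 and returning at 9:
- The enolate is quenched with TMSCl/Et3N and the silyl enol ether (R)-trimethyl{[3-methyl-3-(4-methylpent-3-en-1-yl)cyclohex-1-en-1-yl]oxy}silane F4 is isolated.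
- F4 is combined with 4 in a Mukaiyama aldol reaction (BF3·OEt2, CH2Cl2, −78 °C). This keeps the regiochemistry, involves no basic alkoxide and gives 9.

Step 13. Over-oxidation of the allylic alcohol to the enone, competing attack at C9 or incomplete facial selectivity may lower the return. Fallback, setting out from 20 and returning at 22:
- Kinetic enolisation toward C7 (LiN(SiMe3)2, TESCl, THF, −78 °C) gives methyl (13S)-8-(triethylsilyloxy)-17-norlabd-7-en-15-oate F5.
- Rubottom oxidation (mCPBA, NaHCO3, CH2Cl2, −20 °C), by epoxidation on the α face and silyl migration, gives methyl (13S)-8-oxo-7α-(triethylsilyloxy)-17-norlabdan-15-oate F6.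
- Wittig methylenation as in step 12 gives methyl (13S)-7α-(triethylsilyloxy)labd-8(17)-en-15-oate F7, and TBAF in THF releases 22.

## Further compounds

F1 | step 10 | methyl (13S)-8,8-(ethylenedioxy)-17-norlabd-5-en-15-oate | O1CCOC12CC=C3C(C)(C)CCC[C@]3(C)[C@H]2CC[C@H](C)CC(=O)OC
F2 | step 10 | methyl (13S)-8,8-(ethylenedioxy)-17-norlabdan-15-oate (5α-H) | O1CCOC12CC[C@H]3C(C)(C)CCC[C@]3(C)[C@H]2CC[C@H](C)CC(=O)OC
F3 | step 9 | 5-bromo derivative of 16 (bromine on labdane C5; epimer mixture) | O=C1C=CC(Br)[C@](C)(CCCC(C)(C)Cl)[C@H]1CC[C@H](C)CC(=O)OC
F4 | step 4 | (R)-trimethyl{[3-methyl-3-(4-methylpent-3-en-1-yl)cyclohex-1-en-1-yl]oxy}silane | C[Si](C)(C)OC1=C[C@@](C)(CCC=C(C)C)CCC1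
F5 | step 13 | methyl (13S)-8-(triethylsilyloxy)-17-norlabd-7-en-15-oate | CC[Si](CC)(CC)OC1=CC[C@H]2C(C)(C)CCC[C@]2(C)[C@H]1CC[C@H](C)CC(=O)OC
F6 | step 13 | methyl (13S)-8-oxo-7α-(triethylsilyloxy)-17-norlabdan-15-oate | O=C1[C@H](O[Si](CC)(CC)CC)C[C@H]2C(C)(C)CCC[C@]2(C)[C@H]1CC[C@H](C)CC(=O)OC
F7 | step 13 | methyl (13S)-7α-(triethylsilyloxy)labd-8(17)-en-15-oate | C=C1[C@H](O[Si](CC)(CC)CC)C[C@H]2C(C)(C)CCC[C@]2(C)[C@H]1CC[C@H](C)CC(=O)OC
A1 | alternative 1 | (R)-5-(tert-butyldimethylsilyloxy)-2-methylcyclohex-2-en-1-one | CC1=CC[C@@H](O[Si](C)(C)C(C)(C)C)CC1=O
A2 | alternative 1 | prenyltrimethylsilane | CC(C)=CC[Si](C)(C)C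
A3 | alternative 1 | allyl bromide | C=CCBr
A4 | alternative 1 | 2-allyl-2-methyl-3-(2-methylbut-3-en-2-yl)-5-(tert-butyldimethylsilyloxy)cyclohexan-1-one (C5, C7, C10 as in the target) | C1[C@H](O[Si](C)(C)C(C)(C)C)C[C@@H](C(C)(C)C=C)[C@](C)(CC=C)C1=O
A5 | alternative 1 | 7α-(tert-butyldimethylsilyloxy)-4,4,10-trimethyl-trans-octal-2-en-9-one (labdane numbering) | C1[C@H](O[Si](C)(C)C(C)(C)C)C[C@H]2C(C)(C)C=CC[C@]2(C)C1=O
A6 | alternative 2 | methyl (E)-4,4,8-trimethyl-9-oxodec-2-enoate | CC(=O)C(C)CCCC(C)(C)/C=C/C(=O)OC
A7 | alternative 2 | trans-4,4,10-trimethyldecalin-7,9-dione | O=C1C[C@H]2C(C)(C)CCC[C@]2(C)C(=O)C1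
A8 | alternative 3 | methyl (13S)-8-oxo-7,17-dinorlabdan-15-oate (B-nor; C6 bonded to C8; trans-fused) | O=C1C[C@H]2C(C)(C)CCC[C@]2(C)[C@H]1CC[C@H](C)CC(=O)OC
A9 | alternative 3 | trimethylsilyldiazomethane | C[Si](C)(C)C=[N+]=[N-]
A10 | alternative 3 | methyl (5S,9R,10S,13S)-8-oxo-17-norlabdan-15-oate (identical with 20) | O=C1CC[C@H]2C(C)(C)CCC[C@]2(C)[C@H]1CC[C@H](C)CC(=O)OC
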